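**Retrosynthetic overview**

1. Ring C is made last. Cutting O1–C2 and C2–C3 (Baker–Venkataraman aroyl shift, then cyclodehydration) gives ring B benzoic acid 11 and ring A ω-benzoyloxy ketone 20.
2. Ring B is cut at C2'–C3' and C4'–C5' into methyl coumalate 8 and the (R)-1-methoxyalkyne 7. The strategy rests on the 1,3,4-pattern of ring B: the C4' methoxy donor is para to the acceptor-bearing C1', and the C1''–C4'' chain sits on C3'.
3. Alkyne 7 comes from (S)-isopropenyloxirane 3 (C2'' stereocentre from a hydrolytic kinetic resolution) and lithium methoxyacetylide 5.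
4. Ring A is bought as acetophenone 12; the C6 oxygen is added by Elbs oxidation and the C3 oxygen by Rubottom oxidation.
5. Order of ring formation: ring A (purchased), ring B (step 5), ring C (steps 13–14).

Key step: step 5

Remark: the (S,S)-cobalt salen catalyst is assumed to leave the (S)-epoxide of 2, as it does with propylene oxide and vinyloxirane. Primed locants denote ring B and doubly primed locants the C5 side chain.

**Route**

Step 1
Reactants: 1 methacrolein
Product: 2 rac-2-(prop-1-en-2-yl)oxirane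
Conditions: Me3S+ I−, NaH, DMSO/THF, −5 °C → rt; product distilled out of the mixture
Reagents that add atoms: trimethylsulfonium iodide, C[S+](C)C.[I-]
Why: Corey–Chaykovsky epoxidation, in which the unstabilised sulfonium ylide adds 1,2 to the enal carbonyl and the betaine closes to the vinyl epoxide, formed as the racemate.

Step 2
Reactants: 2 rac-2-(prop-1-en-2-yl)oxirane
Product: 3 (2S)-2-(prop-1-en-2-yl)oxirane
Conditions: (S,S)-(salen)Co(OAc) (0.5 mol%, trivalent cobalt; salen = N,N'-bis(3,5-di-tert-butylsalicylidene)-1,2-cyclohexanediamine dianion), H2O (0.55 equiv), neat, 0 °C → rt; distillation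
Reagents that add atoms: none
Why: Jacobsen hydrolytic kinetic resolution, in which the chiral cobalt salen catalyst should hydrate the (R)-epoxide at its CH2 terminus and leave the volatile (S)-epoxide, whose stereocentre becomes C2'' of the target.

Step 3
Reactants: 4 chloroacetaldehyde dimethyl acetal; 3 (2S)-2-(prop-1-en-2-yl)oxirane
Product: 6 (3R)-6-methoxy-2-methylhex-1-en-5-yn-3-ol, via lithium methoxyacetylide 5 (not isolated)
Conditions: 4 (1.5 equiv), LiNEt2 (3 equiv per 4, from n-BuLi and Et2NH), THF, 0 °C; then 3, DMPU, 0 °C → rt; NH4Cl (aq)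
Reagents that add atoms: none
Why: twofold elimination from the chloroacetal gives the alkoxyacetylide, which should open the monosubstituted epoxide by SN2 attack at the unhindered CH2 terminus because no Lewis acid is present to activate the allylic carbon; the stereocentre is untouched (the descriptor changes from S to R only through CIP priorities).

Step 4
Reactants: 6 (3R)-6-methoxy-2-methylhex-1-en-5-yn-3-ol
Product: 7 tert-butyl{[(3R)-6-methoxy-2-methylhex-1-en-5-yn-3-yl]oxy}dimethylsilane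
Conditions: TBSCl, imidazole, DMF, 0 °C → rt; crude 6 used at once
Reagents that add atoms: tert-butyldimethylsilyl chloride, CC(C)(C)[Si](C)(C)Cl
Why: silylation of a secondary alcohol under imidazole-buffered conditions, which keeps the acid-labile ynol ether intact and blocks lactonisation of the homopropargylic alcohol onto it.

Step 5
Reactants: 7 tert-butyl{[(3R)-6-methoxy-2-methylhex-1-en-5-yn-3-yl]oxy}dimethylsilane; 8 methyl coumalate
Product: 10 methyl 3-[(2R)-2-{[tert-butyl(dimethyl)silyl]oxy}-3-methylbut-3-en-1-yl]-4-methoxybenzoate, via bridged bicyclic lactone 9 (not isolated)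
Conditions: 8 (1.5 equiv), toluene, 80 → 110 °C, sealed base-washed tube, N2
Reagents that add atoms: none
Why: Inverse-electron-demand Diels–Alder reaction in which the nucleophilic, alkyl-bearing carbon of the ynol ether bonds to pyrone C6 (β to the ester and vinylogous to the lactone carbonyl, hence the most electrophilic carbon) and the methoxy-bearing carbon closes onto pyrone C3, giving lactone 9. Retro-[4+2] loss of CO2 from 9 aromatises directly, so ring B is closed by an intermolecular [4+2] cycloaddition (bonds C2'–C3' and C4'–C5') followed by cycloreversion, with no elimination step. The closest known reaction type is the cycloaddition of methyl coumalate with ketene acetals, enol ethers, ynamines and alkynes, which gives benzoates carrying the donor para to the ester. No stereocentre is formed in 10: the bridgehead centres of 9 vanish on aromatisation and C2'' is a spectator. The selectivity needed is the regiochemistry that puts OMe para and the chain meta to the ester, and the matched polarisation of pyrone C6 and the β-carbon of the ynol ether secures it. The unactivated isopropenyl group should not compete as dienophile, and a methyl ynol ether has no β-hydrogen for retro-ene loss on heating.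

Step 6
Reactants: 10 methyl 3-[(2R)-2-{[tert-butyl(dimethyl)silyl]oxy}-3-methylbut-3-en-1-yl]-4-methoxybenzoate
Product: 11 3-[(2R)-2-{[tert-butyl(dimethyl)silyl]oxy}-3-methylbut-3-en-1-yl]-4-methoxybenzoic acid
Conditions: LiOH·H2O, THF/MeOH/H2O, 45 °C; then 1 M HCl to pH 4, 0 °C
Reagents that add atoms: lithium hydroxide, [Li+].[OH-]
Why: ester saponification, which the hindered secondary silyl ether and the isolated alkene should survive.

Step 7
Reactants: 12 2',4'-dihydroxy-6'-methoxyacetophenone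
Product: 13 1-[2-hydroxy-6-methoxy-4-(prop-2-en-1-yloxy)phenyl]ethan-1-one
Conditions: allyl bromide (1.05 equiv), K2CO3, acetone, 50 °C
Reagents that add atoms: allyl bromide, C=CCBr
Why: Williamson etherification that should select the more acidic, non-chelated 4'-OH over the 2'-OH, which is hydrogen-bonded to the ketone.

Step 8
Reactants: 13 1-[2-hydroxy-6-methoxy-4-(prop-2-en-1-yloxy)phenyl]ethan-1-one
Product: 15 1-[3,6-dihydroxy-2-methoxy-4-(prop-2-en-1-yloxy)phenyl]ethan-1-one, via potassium aryl sulfate 14 (not isolated)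
Conditions: K2S2O8, NaOH (aq), pyridine, 0 °C → rt; acidify to pH 5 and extract unreacted 13 for recycling; then HCl (aq), 80 °C, N2
Reagents that add atoms: potassium peroxodisulfate, [K+].[K+].[O-]S(=O)(=O)OOS(=O)(=O)[O-]
Why: Elbs persulfate oxidation, in which the phenoxide attacks the peroxide oxygen through the carbon para to O− (C5', the future C6) and the aryl sulfate is then hydrolysed to the hydroquinone.

Step 9
Reactants: 15 1-[3,6-dihydroxy-2-methoxy-4-(prop-2-en-1-yloxy)phenyl]ethan-1-one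
Product: 16 1-[6-hydroxy-2,3-dimethoxy-4-(prop-2-en-1-yloxy)phenyl]ethan-1-one
Conditions: MeI (1.1 equiv), K2CO3 (1.1 equiv), acetone, 40 °C, N2
Reagents that add atoms: iodomethane, CI
Why: selective O-methylation of the free 5'-OH, since the 2'-OH is held in a hydrogen bond to the ketone and alkylates much more slowly.

Step 10
Reactants: 16 1-[6-hydroxy-2,3-dimethoxy-4-(prop-2-en-1-yloxy)phenyl]ethan-1-one
Product: 19 2-hydroxy-1-[6-hydroxy-2,3-dimethoxy-4-(prop-2-en-1-yloxy)phenyl]ethan-1-one, via bis-silylated enol ether 17 (not isolated), via alpha-silyloxy ketone 18 (not isolated)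
Conditions: TMSOTf (2.3 equiv), Et3N, CH2Cl2, 0 °C; solvent switch; mCPBA (1.05 equiv), CH2Cl2, −20 → 0 °C; then citric acid (cat.), MeOH, rt
Reagents that add atoms: meta-chloroperoxybenzoic acid, OOC(=O)c1cccc(Cl)c1
Why: Rubottom oxidation, in which the silyl enol ether is the most electron-rich alkene and is epoxidised ahead of the allyl ether, silyl migration gives the α-silyloxy ketone, and methanolysis frees the ketol and the phenol.

Step 11
Reactants: 19 2-hydroxy-1-[6-hydroxy-2,3-dimethoxy-4-(prop-2-en-1-yloxy)phenyl]ethan-1-one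
Product: 20 2-[6-hydroxy-2,3-dimethoxy-4-(prop-2-en-1-yloxy)phenyl]-2-oxoethyl benzoate
Conditions: BzCl (1.05 equiv), pyridine, CH2Cl2, −20 → 0 °C
Reagents that add atoms: benzoyl chloride, O=C(Cl)c1ccccc1
Why: selective O-acylation of the primary ketol hydroxyl, the chelated and flanked 2'-OH being far less reactive without an acyl-transfer catalyst.

Step 12
Reactants: 11 3-[(2R)-2-{[tert-butyl(dimethyl)silyl]oxy}-3-methylbut-3-en-1-yl]-4-methoxybenzoic acid; 20 2-[6-hydroxy-2,3-dimethoxy-4-(prop-2-en-1-yloxy)phenyl]-2-oxoethyl benzoate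
Product: 21 2-[(benzoyloxy)acetyl]-3,4-dimethoxy-5-(prop-2-en-1-yloxy)phenyl 3-[(2R)-2-{[tert-butyl(dimethyl)silyl]oxy}-3-methylbut-3-en-1-yl]-4-methoxybenzoate
Conditions: EDC·HCl, DMAP, CH2Cl2, rt
Reagents that add atoms: none
Why: Steglich esterification, in which the acylpyridinium is reactive enough to acylate the chelated phenol and no acid chloride has to be made in the presence of the silyl ether.

Step 13
Reactants: 21 2-[(benzoyloxy)acetyl]-3,4-dimethoxy-5-(prop-2-en-1-yloxy)phenyl 3-[(2R)-2-{[tert-butyl(dimethyl)silyl]oxy}-3-methylbut-3-en-1-yl]-4-methoxybenzoate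
Product: 22 1-{3-[(2R)-2-{[tert-butyl(dimethyl)silyl]oxy}-3-methylbut-3-en-1-yl]-4-methoxyphenyl}-3-[6-hydroxy-2,3-dimethoxy-4-(prop-2-en-1-yloxy)phenyl]-1,3-dioxopropan-2-yl benzoate
Conditions: LiN(SiMe3)2 (3 equiv), THF, −78 → −20 °C; then AcOH
Reagents that add atoms: none
Why: Baker–Venkataraman rearrangement, in which the ketone enolate attacks the aryl ester through a six-membered transition state and moves the ring B aroyl group from oxygen to carbon (forming C2–C3); the new CH(OBz) centre is uncontrolled and is removed in step 14.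

Step 14
Reactants: 22 the 2-benzoyloxy-1,3-diketone from step 13
Product: 24 2-{3-[(2R)-2-{[tert-butyl(dimethyl)silyl]oxy}-3-methylbut-3-en-1-yl]-4-methoxyphenyl}-5,6-dimethoxy-4-oxo-7-(prop-2-en-1-yloxy)-4H-chromen-3-yl benzoate, via 2-hydroxyflavanone hemiketal 23 (not isolated)
Conditions: NaOAc, AcOH, 90 °C
Reagents that add atoms: none
Why: cyclodehydration, in which the 2'-OH adds to the ring B ketone (forming O1–C2) and the hemiketal loses water to close ring C; the buffered weak acid should not protonate the isopropenyl alkene, whose cation would be destabilised by the adjacent silyloxy carbon.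

Step 15
Reactants: 24 the 3-benzoyloxy-7-allyloxyflavone from step 14
Product: 26 2-{3-[(2R)-2-{[tert-butyl(dimethyl)silyl]oxy}-3-methylbut-3-en-1-yl]-4-methoxyphenyl}-3,7-dihydroxy-5,6-dimethoxy-4H-chromen-4-one, via 3-hydroxy-7-allyloxyflavone 25 (not isolated)
Conditions: K2CO3, MeOH/THF (degassed), rt; then Pd(PPh3)4 (5 mol%, zerovalent palladium), 50 °C
Reagents that add atoms: none
Why: methanolysis of the enol benzoate followed by Tsuji–Trost deallylation of the aryl allyl ether with methoxide as allyl acceptor, conditions that use no Lewis acid and so leave the 5-OMe, the silyl ether and the isopropenyl group alone.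

Step 16
Reactants: 26 the 3,7-dihydroxyflavone silyl ether from step 15
Product: 27 3,7-dihydroxy-2-{3-[(2R)-2-hydroxy-3-methylbut-3-en-1-yl]-4-methoxyphenyl}-5,6-dimethoxy-4H-chromen-4-one (target)
Conditions: Bu4NF, AcOH, THF, 0 °C → rt
Reagents that add atoms: none
Why: fluoride desilylation buffered with acetic acid, which frees the secondary allylic alcohol without acid or base strong enough to ionise it or to touch the C2'' stereocentre.

**Compound list**

1 | methacrolein (2-methylprop-2-enal) | C=C(C)C=O | starting material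
2 | rac-2-(prop-1-en-2-yl)oxirane | C=C(C)C1CO1 | intermediate
3 | (2S)-2-(prop-1-en-2-yl)oxirane | C=C(C)[C@H]1CO1 | intermediate
4 | chloroacetaldehyde dimethyl acetal (2-chloro-1,1-dimethoxyethane) | COC(CCl)OC | starting material
5 | lithium methoxyacetylide | [Li]C#COC | intermediate (not isolated)
6 | (3R)-6-methoxy-2-methylhex-1-en-5-yn-3-ol | C=C(C)[C@H](O)CC#COC | intermediate
7 | tert-butyl{[(3R)-6-methoxy-2-methylhex-1-en-5-yn-3-yl]oxy}dimethylsilane | C=C(C)[C@H](O[Si](C)(C)C(C)(C)C)CC#COC | intermediate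
8 | methyl coumalate (methyl 2-oxo-2H-pyran-5-carboxylate) | COC(=O)c1ccc(=O)oc1 | starting material
9 | methyl 7-[(2R)-2-{[tert-butyl(dimethyl)silyl]oxy}-3-methylbut-3-en-1-yl]-8-methoxy-3-oxo-2-oxabicyclo[2.2.2]octa-5,7-diene-6-carboxylate (both bridgehead epimers) | O=C1OC2C(C(=O)OC)=CC1C(OC)=C2C[C@@H](O[Si](C)(C)C(C)(C)C)C(C)=C | intermediate (not isolated)
10 | methyl 3-[(2R)-2-{[tert-butyl(dimethyl)silyl]oxy}-3-methylbut-3-en-1-yl]-4-methoxybenzoate | C=C(C)[C@H](O[Si](C)(C)C(C)(C)C)Cc1cc(C(=O)OC)ccc1OC | intermediate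
11 | 3-[(2R)-2-{[tert-butyl(dimethyl)silyl]oxy}-3-methylbut-3-en-1-yl]-4-methoxybenzoic acid | C=C(C)[C@H](O[Si](C)(C)C(C)(C)C)Cc1cc(C(=O)O)ccc1OC | intermediate
12 | 2',4'-dihydroxy-6'-methoxyacetophenone | CC(=O)c1c(O)cc(O)cc1OC | starting material
13 | 1-[2-hydroxy-6-methoxy-4-(prop-2-en-1-yloxy)phenyl]ethan-1-one | CC(=O)c1c(O)cc(OCC=C)cc1OC | intermediate
14 | potassium 3-acetyl-4-hydroxy-2-methoxy-6-(prop-2-en-1-yloxy)phenyl sulfate | CC(=O)c1c(O)cc(OCC=C)c(OS(=O)(=O)[O-])c1OC.[K+] | intermediate (not isolated)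
15 | 1-[3,6-dihydroxy-2-methoxy-4-(prop-2-en-1-yloxy)phenyl]ethan-1-one | CC(=O)c1c(O)cc(OCC=C)c(O)c1OC | intermediate
16 | 1-[6-hydroxy-2,3-dimethoxy-4-(prop-2-en-1-yloxy)phenyl]ethan-1-one | CC(=O)c1c(O)cc(OCC=C)c(OC)c1OC | intermediate
17 | {[1-{2,3-dimethoxy-4-(prop-2-en-1-yloxy)-6-[(trimethylsilyl)oxy]phenyl}ethenyl]oxy}trimethylsilane | C=C(O[Si](C)(C)C)c1c(O[Si](C)(C)C)cc(OCC=C)c(OC)c1OC | intermediate (not isolated)
18 | 1-{2,3-dimethoxy-4-(prop-2-en-1-yloxy)-6-[(trimethylsilyl)oxy]phenyl}-2-[(trimethylsilyl)oxy]ethan-1-one | C[Si](C)(C)OCC(=O)c1c(O[Si](C)(C)C)cc(OCC=C)c(OC)c1OC | intermediate (not isolated)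
19 | 2-hydroxy-1-[6-hydroxy-2,3-dimethoxy-4-(prop-2-en-1-yloxy)phenyl]ethan-1-one | OCC(=O)c1c(O)cc(OCC=C)c(OC)c1OC | intermediate
20 | 2-[6-hydroxy-2,3-dimethoxy-4-(prop-2-en-1-yloxy)phenyl]-2-oxoethyl benzoate | O=C(OCC(=O)c1c(O)cc(OCC=C)c(OC)c1OC)c1ccccc1 | intermediate
21 | 2-[(benzoyloxy)acetyl]-3,4-dimethoxy-5-(prop-2-en-1-yloxy)phenyl 3-[(2R)-2-{[tert-butyl(dimethyl)silyl]oxy}-3-methylbut-3-en-1-yl]-4-methoxybenzoate | C=C(C)[C@H](O[Si](C)(C)C(C)(C)C)Cc1cc(C(=O)Oc2cc(OCC=C)c(OC)c(OC)c2C(=O)COC(=O)c2ccccc2)ccc1OC | intermediate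
22 | 1-{3-[(2R)-2-{[tert-butyl(dimethyl)silyl]oxy}-3-methylbut-3-en-1-yl]-4-methoxyphenyl}-3-[6-hydroxy-2,3-dimethoxy-4-(prop-2-en-1-yloxy)phenyl]-1,3-dioxopropan-2-yl benzoate (epimers at C2 and enol forms) | C=C(C)[C@H](O[Si](C)(C)C(C)(C)C)Cc1cc(C(=O)C(OC(=O)c2ccccc2)C(=O)c2c(O)cc(OCC=C)c(OC)c2OC)ccc1OC | intermediate
23 | 2-{3-[(2R)-2-{[tert-butyl(dimethyl)silyl]oxy}-3-methylbut-3-en-1-yl]-4-methoxyphenyl}-2-hydroxy-5,6-dimethoxy-4-oxo-7-(prop-2-en-1-yloxy)-3,4-dihydro-2H-chromen-3-yl benzoate (ring stereocentres uncontrolled) | C=C(C)[C@H](O[Si](C)(C)C(C)(C)C)Cc1cc(C2(O)Oc3cc(OCC=C)c(OC)c(OC)c3C(=O)C2OC(=O)c2ccccc2)ccc1OC | intermediate (not isolated)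
24 | 2-{3-[(2R)-2-{[tert-butyl(dimethyl)silyl]oxy}-3-methylbut-3-en-1-yl]-4-methoxyphenyl}-5,6-dimethoxy-4-oxo-7-(prop-2-en-1-yloxy)-4H-chromen-3-yl benzoate | C=C(C)[C@H](O[Si](C)(C)C(C)(C)C)Cc1cc(-c2oc3cc(OCC=C)c(OC)c(OC)c3c(=O)c2OC(=O)c2ccccc2)ccc1OC | intermediate
25 | 2-{3-[(2R)-2-{[tert-butyl(dimethyl)silyl]oxy}-3-methylbut-3-en-1-yl]-4-methoxyphenyl}-3-hydroxy-5,6-dimethoxy-7-(prop-2-en-1-yloxy)-4H-chromen-4-one | C=C(C)[C@H](O[Si](C)(C)C(C)(C)C)Cc1cc(-c2oc3cc(OCC=C)c(OC)c(OC)c3c(=O)c2O)ccc1OC | intermediate (not isolated)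
26 | 2-{3-[(2R)-2-{[tert-butyl(dimethyl)silyl]oxy}-3-methylbut-3-en-1-yl]-4-methoxyphenyl}-3,7-dihydroxy-5,6-dimethoxy-4H-chromen-4-one | C=C(C)[C@H](O[Si](C)(C)C(C)(C)C)Cc1cc(-c2oc3cc(O)c(OC)c(OC)c3c(=O)c2O)ccc1OC | intermediate
27 | 3,7-dihydroxy-2-{3-[(2R)-2-hydroxy-3-methylbut-3-en-1-yl]-4-methoxyphenyl}-5,6-dimethoxy-4H-chromen-4-one | C=C(C)[C@H](O)Cc1cc(-c2oc3cc(O)c(OC)c(OC)c3c(=O)c2O)ccc1OC | target

**Step count**

Total: 16 steps. Longest linear sequence: 11 steps (steps 1–6, then 12–16); the ring A branch is 10 steps (steps 7–11, then 12–16).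

**Steps most likely to fail**

Step 5 (key cycloaddition). The ynol ether may oligomerise, or be hydrated by traces of acid, faster than it cycloadds, and regiocontrol may erode at the temperature needed. The fallback buys ring B and sets the stereocentre by kinetic resolution; it sets out from methacrolein 1 and returns at benzoate 10. Commercial methyl 3-(bromomethyl)-4-methoxybenzoate F1 is converted with Zn dust and LiCl in THF into [5-(methoxycarbonyl)-2-methoxybenzyl]zinc bromide F2. F2 adds 1,2 to 1 (MgCl2, THF, 0 °C → rt) to give racemic methyl 3-(2-hydroxy-3-methylbut-3-en-1-yl)-4-methoxybenzoate F3. Sharpless kinetic resolution (Ti(OiPr)4, L-(+)-diisopropyl tartrate, t-BuOOH (0.6 equiv), 4 Å molecular sieves, CH2Cl2, −20 °C) should epoxidise the (S)-enantiomer and leave methyl 3-[(2R)-2-hydroxy-3-methylbut-3-en-1-yl]-4-methoxybenzoate F4. Silylation of F4 (TBSCl, imidazole, DMF) gives 10.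

Step 3 (epoxide opening). Without a Lewis acid the opening may be slow, so that the acetylide decays or attack at the allylic carbon or the alkene terminus begins to compete. The fallback replaces the epoxide by a primary triflate with only one electrophilic carbon; it sets out from racemic epoxide 2 and returns at silyl ether 7. Resolution of 2 with the (R,R)-cobalt salen catalyst and H2O (0.45 equiv) gives (2S)-3-methylbut-3-ene-1,2-diol F5. Bis-silylation (TBSCl, imidazole, DMF) gives (2S)-1,2-bis{[tert-butyl(dimethyl)silyl]oxy}-3-methylbut-3-ene F6. Selective cleavage of the primary silyl ether (HF·pyridine, pyridine/THF, 0 °C) gives (2S)-2-{[tert-butyl(dimethyl)silyl]oxy}-3-methylbut-3-en-1-ol F7. Tf2O and 2,6-lutidine in CH2Cl2 at −78 °C give (2S)-2-{[tert-butyl(dimethyl)silyl]oxy}-3-methylbut-3-en-1-yl trifluoromethanesulfonate F8. Alkylation of lithium methoxyacetylide 5 with F8 (THF/DMPU, −78 → −20 °C) gives 7 directly.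

Step 10 (Rubottom oxidation). Enol silylation of the hindered ketone may be incomplete, and the peracid may oxidise the electron-rich ring or the allyl ether. The fallback introduces the C3 oxygen after the aroyl shift; it sets out from acetophenone 16 (with acid 11) and returns at diketone 22. Steglich esterification of 16 with 11 (EDC·HCl, DMAP, CH2Cl2) gives 2-acetyl-3,4-dimethoxy-5-(prop-2-en-1-yloxy)phenyl 3-[(2R)-2-{[tert-butyl(dimethyl)silyl]oxy}-3-methylbut-3-en-1-yl]-4-methoxybenzoate F9. Baker–Venkataraman rearrangement (LiN(SiMe3)2, THF, −78 → −20 °C) gives 1-{3-[(2R)-2-{[tert-butyl(dimethyl)silyl]oxy}-3-methylbut-3-en-1-yl]-4-methoxyphenyl}-3-[6-hydroxy-2,3-dimethoxy-4-(prop-2-en-1-yloxy)phenyl]propane-1,3-dione F10. α-Benzoyloxylation of the diketone enolate with dibenzoyl peroxide (Cs2CO3, THF, 0 °C) gives 22.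

**Further compounds**

F1 | step 5 | methyl 3-(bromomethyl)-4-methoxybenzoate (purchased) | COC(=O)c1ccc(OC)c(CBr)c1
F2 | step 5 | [5-(methoxycarbonyl)-2-methoxybenzyl]zinc bromide | COC(=O)c1ccc(OC)c(C[Zn]Br)c1
F3 | step 5 | rac-methyl 3-(2-hydroxy-3-methylbut-3-en-1-yl)-4-methoxybenzoate | C=C(C)C(O)Cc1cc(C(=O)OC)ccc1OC
F4 | step 5 | methyl 3-[(2R)-2-hydroxy-3-methylbut-3-en-1-yl]-4-methoxybenzoate | C=C(C)[C@H](O)Cc1cc(C(=O)OC)ccc1OC
F5 | step 3 | (2S)-3-methylbut-3-ene-1,2-diol | C=C(C)[C@H](O)CO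
F6 | step 3 | (2S)-1,2-bis{[tert-butyl(dimethyl)silyl]oxy}-3-methylbut-3-ene | C=C(C)[C@H](O[Si](C)(C)C(C)(C)C)CO[Si](C)(C)C(C)(C)C
F7 | step 3 | (2S)-2-{[tert-butyl(dimethyl)silyl]oxy}-3-methylbut-3-en-1-ol | C=C(C)[C@H](O[Si](C)(C)C(C)(C)C)CO
F8 | step 3 | (2S)-2-{[tert-butyl(dimethyl)silyl]oxy}-3-methylbut-3-en-1-yl trifluoromethanesulfonate | C=C(C)[C@H](O[Si](C)(C)C(C)(C)C)COS(=O)(=O)C(F)(F)F
F9 | step 10 | 2-acetyl-3,4-dimethoxy-5-(prop-2-en-1-yloxy)phenyl 3-[(2R)-2-{[tert-butyl(dimethyl)silyl]oxy}-3-methylbut-3-en-1-yl]-4-methoxybenzoate | C=C(C)[C@H](O[Si](C)(C)C(C)(C)C)Cc1cc(C(=O)Oc2cc(OCC=C)c(OC)c(OC)c2C(C)=O)ccc1OC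
F10 | step 10 | 1-{3-[(2R)-2-{[tert-butyl(dimethyl)silyl]oxy}-3-methylbut-3-en-1-yl]-4-methoxyphenyl}-3-[6-hydroxy-2,3-dimethoxy-4-(prop-2-en-1-yloxy)phenyl]propane-1,3-dione | C=C(C)[C@H](O[Si](C)(C)C(C)(C)C)Cc1cc(C(=O)CC(=O)c2c(O)cc(OCC=C)c(OC)c2OC)ccc1OC
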